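The substrate is short-lived.

| flask | substrate | remark | time |
|---|---|---|---|
| north-west | 0.80 M | run made earlier |  |
| north-east | 0.40 M | run made earlier |  |
| north | 0.60 M | run made earlier |  |
| green | 0.80 M | one stirred flow tank at steady state, fed with the mixture as stated, mean residence time 5.0 min |  |
| grey | 0.80 M | a closed flask charged with all of it at once and left for 5.0 min | 5.0 min |
| violet | 0.80 M | a tube with plug flow, the mixed feed as stated, residence time 5.0 min | 5.0 min |

| run | time / min | target / % |
|---|---|---|
| north-west | 0.417 | 17.8 |
| north-west | 0.833 | 26.2 |
| north-west | 1.33 | 32.3 |
| north-west | 1.50 | 32.3 |
| north-west | 2.00 | 34.4 |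
| north-west | 2.50 | 34.9 |
| north-west | 3.00 | 36.0 |
| north-east | 0.500 | 20.8 |
| north-east | 0.667 | 24.9 |
| north-east | 1.00 | 31.7 |
| north-east | 1.50 | 35.8 |
| north-east | 2.50 | 38.9 |
| north-east | 4.00 | 40.8 |
| north-east | 6.00 | 42.9 |
| north | 0.500 | 20.0 |
| north | 0.667 | 23.2 |
| north | 1.00 | 29.0 |
| north | 1.50 | 34.4 |
| north | 2.50 | 36.5 |
| north | 4.00 | 38.4 |
| north | 6.00 | 40.1 |

(standard deviation of a reading: 1 percentage point)

- the stated concentrations are those of everything mixed, before any reaction; amounts are the same in each set-up
- the numbers in the tables scatter with a standard deviation of 1 percentage point
- the earlier runs were made in a closed, stirred flask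

- the set-up with the highest amount of target at the outlet or at the end, in percent of the substrate put in ("none" if the first two lie within 2 percentage points) (green / grey / violet / none)
- amount of target at the outlet or at the end, in percent of the substrate put in, green
- amount of target at the outlet or at the end, in percent of the substrate put in, grey
- amount of target at the outlet or at the end, in percent of the substrate put in, violet

In the north-west run, target reads 17.8% at 0.417 min and 36.0% at 3.00 min. Read as an exponential approach, these two readings give substrate a loss constant of 1.64 /min. Multiplied by 5.0 min, it gives 8.18: the number of substrate lifetimes within the time on offer, the Damköhler number.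

The grey flask and the violet tube give every portion the same 5.0 min. By this reckoning both keep 0.0280% of the substrate, so both should stand near the last north-west reading, 36.0%. The green tank keeps a fraction 1/(1+Da), 10.9%, so it runs at c(substrate) = 0.0872 M, lower than the north-east charge.

One number does not suffice. It gives the green tank's loss, but the gain must come from the readings: at 2.50 min target reads 38.9% from 0.40 M, against 34.9% from 0.80 M. Taking the last north-east reading, 42.9% at 6.00 min, as the green tank's share and multiplying by its conversion gives 38.2%. That is 2.2 percentage points above the value taken for grey and violet, over the margin 2 points by less than the scatter 1 point. The call here is therefore "none".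

The forecast gives 38.5% for green, 38.2% for grey and 38.2% for violet, hence none (“All lie within 2 points”), with grey and violet higher than the north-west reading used here.

The simulation gives 38.8% for green, 37.7% for grey and 37.7% for violet, so the best is none.

    2 substrate → homo dimer (k = 0.00762 /M/s)
    substrate → side product (k = 0.0112 /s)
    substrate → target (k = 0.0102 /s)

The slowest mode of the violet tube has a half-life of 0.539 min at 5.00 min, far shorter than the 5.0 min on offer. The violet tube ends with 0.10% substrate, against 0.0280% reckoned from the carried number. For violet read at 80 s, the same constant gives 11.3% substrate and, from the last north-west reading, 31.9% target. That violet reading holds 12% substrate and 32.1% target.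

The data are simulated from invented constants.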